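(The runs come from a simulation with constants of no real substance, and the scatter is random.)

Take the balanced charge with no D lost as the zero of the scale, where chains have no stop, and read each length as a distance from it.

in all of them: Z 0.162 M
- ochre: X 0.14 M; D 1 equiv; run made earlier
- teal: X 0.51 M; D 1 equiv; run made earlier
- south-east: X 0.81 M; D 1.00 equiv; time 30 min
- south-west: X 0.20 M; D 1.00 equiv; time 30 min

- ochre (time / min: E / %, X / %): 1.50: 57.0, 43.5; 2.50: 67.0, 32.3; 4.00: 74.3, 26.5; 6.00: 77.8, 22.1; 10.0: 80.2, 19.2; 15.0: 80.8, 18.7; 20.0: 81.8, 18.1
- teal (time / min: E / %, X / %): 3.00: 87.8, 11.7; 6.00: 91.3, 10.0; 10.0: 92.2, 7.1; 12.0: 92.7, 8.3; 15.0: 92.5, 7.2; 20.0: 91.5, 7.9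

(each reading ± 0.5 percentage points)

- each molecule carries two end groups: a chain counts once for every two ends that are left, dead ends included; the units are half of the end groups of the two monomers charged
- candidate steps: X + D -> E + Q; D + Z -> L; D -> J; E -> G
- a link that another step uses up counts as cut, two dead ends; so do two ends of one kind that react with each other

* which of the two ends with the longer chains by the average number of monomer units in a chain (unreacted monomers counted as chains of one) ("neither" if they lie within 10%) (south-east / south-west / neither)
* average number of monomer units in a chain (unreacted monomers counted as chains of one) at the end, south-east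
* average number of monomer units in a chain (unreacted monomers counted as chains of one) at the end, south-west

I turned the question round and asked what would have to be true for south-west to tie with south-east. X stalled in both earlier runs, and since X and D were charged equal, I took the X left at the stall as the D lost, with D the limiting reagent. I treated that loss as pseudo-first-order in D, with [Z] at its charge, competing with X + D. Units then equal [X]start and chains equal [X]end, so:

[X]end = s · ln([X]start/[X]end)

N = [X]start/[X]end, so N ln N = [X]start/s

The last readings gave s = 0.0148 M in ochre and 0.0159 M in teal. I kept the mean, 0.0153 M, as the loss scale, the [X] at which D is lost as fast as it couples.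

A tie asks s to grow in step with [X]start, by 4.05 times from south-west to south-east. From ochre to teal, s read 1.07 times as large, less than the 3.64 times of [X]start, with the readings scattered by 0.5 percentage points. So I expected no tie:

south-east: [X]start/s = 52.8, N = 18.2

south-west: [X]start/s = 13.0, N = 6.83

The forecast chose south-east, with 18.4 and 6.9, holding that “E stays flat after the plateau, so links are not being cut”; my lengths stand below its two.

The flask gave south-east, with 15.4 in south-east and 6.50 in south-west.

    X + D → E + Q (k = 7.00 M⁻¹ min⁻¹)
    D + Z → L (k = 0.338 M⁻¹ min⁻¹)
    D → J (k = 0.0511 min⁻¹)
    E → G (k = 4.30 × 10⁻⁴ min⁻¹)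

At 30.0 min, south-east held X at 5.29%, against 5.49% from s, and G at 1.19%; each cut link adds a chain, and X plus G gives a length of 15.4. The neighbouring flask is south-east read at 80 min, where G stood at 3.18%. The same reckoning, with X from s plus that G, gives 11.5. That flask held X at 5.29% and E at 91.5%, and its chains averaged 11.8 units.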